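The data come from a simulation from invented constants.

In a one-step world J and E run on to X and nothing else touches E, but Friday's run says otherwise. The apparent rate of J's loss, as read, is 0.109 min⁻¹ over the first 6.00 min and 0.0931 min⁻¹ between 6.00 min and 12.0 min, so E sinks by 0.0258 min⁻¹ of itself, while J's own demand takes 0.00940 min⁻¹. I put the difference, 0.0164 min⁻¹, down to E burning to Z.

- Wednesday's (time / min: X / %, J / %): 3.00: 0, 99.3; 4.00: 0, 98.2; 6.00: 0.4, 98.8; 10.0: 0, 98.0; 15.0: 0, 97.4; 25.0: 1.6, 94.7; 40.0: 2.8, 92.2
- Friday's (time / min: X / %, J / %): 0.667: 0.4, 91.8; 2.00: 1.7, 79.3; 3.00: 2.5, 70.2; 4.00: 8.4, 63.3; 6.00: 11.0, 52.1; 8.00: 19.2, 42.0; 12.0: 32.7, 29.8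

(readings scatter by 1 percentage point)

So I hand over one number, the split ratio 0.0151 M⁻¹ s⁻¹ over that burning rate, which is 55.4 M⁻¹: the rate constant of J with E over the rate constant of E's burning, a ratio that carries a unit and must be multiplied by J's concentration of the moment to say how E divides between its two users, so that the division shifts as J falls. At one temperature, while both users run first order in E, the logarithm of J's fall equals this ratio times the Z made, whatever the clock says.

For whoever takes the bench: these are the flasks and the questions.

| flask | J | E | temperature | remark | time |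
|---|---|---|---|---|---|
| Wednesday's | 0.020 M | 1.5 equiv | 60 °C | run made earlier |  |
| Friday's | 0.020 M | 6 equiv | 90 °C | run made earlier |  |
| dawn | 0.020 M | 3.00 equiv | 65 °C |  | 30 min |
| spring | 0.020 M | 3.00 equiv | 90 °C |  | 30 min |
| dusk | 0.020 M | 3.00 equiv | 115 °C |  | 30 min |

- the flask with the highest amount of X, in percent of the J charged ("all alike" if they lie within 1.5 percentage points) (dawn / spring / dusk / all alike)
- final X, as a percentage of the J charged, in dawn
- final X, as a percentage of the J charged, in spring
- final X, as a percentage of the J charged, in dusk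

- the numbers in the tables scatter with a standard deviation of 1 percentage point
- candidate steps: E -> Z; D <-> G; J + E -> D + L; D <-> X

In each flask J and E make D and L, and D passes on to X. Please leave the E charge as written, since the floor I give next is reckoned on that amount. At the far end of dusk, if J takes its whole claim on E and the rest burns, and if Friday's ratio still holds there, which I can't test, J stops near 10.9%. On X I commit to nothing of my own.

The forecast names dusk as richest in X, with 5%, 47% and 75% for dawn, spring and dusk, saying “E burns off, so about 85–90% is consumed and D converts quickly”.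

The flasks give 2.64%, 44.3% and 36.8%, and the richest is spring.

    E → Z (k = 2.20 × 10⁻⁴ s⁻¹, Ea = 114 kJ mol⁻¹)
    D ⇌ G (K = 2.00, k = 4.80 × 10⁻⁵ s⁻¹, Ea = 124 kJ mol⁻¹, ΔH = −65.0 kJ mol⁻¹)
    J + E → D + L (k = 0.0170 M⁻¹ s⁻¹, Ea = 88.0 kJ mol⁻¹)
    D ⇌ X (K = 2.50, k = 0.00180 s⁻¹, Ea = 96.0 kJ mol⁻¹, ΔH = −38.0 kJ mol⁻¹)
    (constants at 90 °C)

At 30.0 min dusk's E is down to 0.427%, with J at 15.0% against my floor of 10.9%. The split ratio counted from J's fall and the Z made is 44.4 M⁻¹ in dusk and 77.3 M⁻¹ in spring, so dusk hands more of its E to Z. J went about where the ratio put it, and the missing X lies further along: with the backward step from X to D taken away, dusk ends at 84.3% of X instead of 36.8%.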